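The lactone chain is numbered C1 (C=O) to C7 (benzylic CH). The ring-fusion carbons C3 and C4 of the cis-fused furo[3,2-b]furanone carry vicinal oxygens: C3 holds the oxolane oxygen O6, and C4 holds the lactone oxygen bound to C1. This threo pair is traced back to a Z C3=C4 alkene, and O6 and C1 are temporarily joined through an ester linkage. Ring-closing metathesis of the diene ester (the but-3-enoate of a C6 homoallylic alcohol carrying a CH(OTIPS)Ph arm) makes C3=C4 and the seven-membered lactone in one operation, with ring size enforcing Z geometry. Directed epoxidation, base-induced reorganisation to the bicycle and a final invertive Mitsunobu coupling with (S)-pinocembrin complete the target.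

Key step: step 5

Remarks on the chemistry
- Chain length: the alcohol half of the metathesis precursor is a 1-phenylpent-4-en-2-yl unit (C7, C6, C5, C4 and one terminal CH2), since a hex-5-enyl unit would close an eight-membered ring; the metathesis product is a 6,7-dihydrooxepin-2(3H)-one with its alkene between ring positions 4 and 5.
- Configuration: the target is C3 R, C4 R, C6 S, C7 S and flavanone C2 S; C7 is carried as R (anti to C6 S) and is inverted only in the last step.
- Protecting group: TIPS is used on O7 because O6 is set free next to it under basic conditions, where a smaller silyl group could shift to O6 and hand the nucleophile role to O7.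
- O6–C3 bond: it is made by conjugate addition after base-induced epoxide isomerisation, not by a 5-endo-tet epoxide opening; both paths lead to the same cis-fused product.
- Assumption: methyl (R)-mandelate, (−)-B-allyldiisopinocampheylborane (pentane solution), but-3-enoic acid and (S)-pinocembrin are bought, the chiral ones as single enantiomers.

Step 1
Reactants: 1 methyl (R)-mandelate
Product: 2 methyl (2R)-2-phenyl-2-[(triisopropylsilyl)oxy]acetate
Conditions: TIPSOTf, 2,6-lutidine, CH2Cl2, 0 °C → rt
Reagents that add atoms: triisopropylsilyl trifluoromethanesulfonate, CC(C)[Si](C(C)C)(C(C)C)OS(=O)(=O)C(F)(F)F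
Why: O-silylation of a secondary alcohol with a silyl triflate and a hindered pyridine base that is too weak to enolise the ester, so C7 stays R.

Step 2
Reactants: 2 methyl (2R)-2-phenyl-2-[(triisopropylsilyl)oxy]acetate
Product: 3 (2R)-2-phenyl-2-[(triisopropylsilyl)oxy]acetaldehyde
Conditions: DIBAL-H (1.1 equiv), toluene, −78 °C; MeOH, then aq Rochelle salt; crude 3 used at once
Reagents that add atoms: none
Why: Partial ester reduction with DIBAL-H, in which the tetrahedral aluminium hemiacetal persists at −78 °C and collapses only on quench, so over-reduction is avoided and the enolisable C7 centre is spared by skipping chromatography.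

Step 3
Reactants: 3 (2R)-2-phenyl-2-[(triisopropylsilyl)oxy]acetaldehyde; 4 (−)-B-allyldiisopinocampheylborane, the reagent derived from (+)-α-pinene
Product: 6 (1R,2S)-1-phenyl-1-[(triisopropylsilyl)oxy]pent-4-en-2-ol, via borinate ester 5 (not isolated)
Conditions: Et2O, −78 °C; then pH 7 phosphate buffer, MeOH, 30% H2O2, 0 °C → rt
Reagents that add atoms: none
Why: Brown asymmetric allylboration through a closed chair transition state, in which the isopinocampheyl ligands send the allyl group to the Si face of the aldehyde and set C6 as S (anti to O7); this matches the intrinsic anti preference of α-silyloxy aldehydes, so control does not rest on a Felkin-type bias that is ambiguous when phenyl and silyloxy compete for the anti position, and the cold base-free medium with buffered oxidation spares C7 and the silyl ether.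

Step 4
Reactants: 6 (1R,2S)-1-phenyl-1-[(triisopropylsilyl)oxy]pent-4-en-2-ol; 7 but-3-enoic acid
Product: 8 (1R,2S)-1-phenyl-1-[(triisopropylsilyl)oxy]pent-4-en-2-yl but-3-enoate
Conditions: DCC, DMAP (10 mol %), CH2Cl2, 0 °C → rt
Reagents that add atoms: none
Why: Steglich esterification, which acylates O6 with retention at C6, while low temperature and a small DMAP charge keep the but-3-enoyl double bond from moving into conjugation, as would occur by the ketene route from an acid chloride and amine.

Step 5
Reactants: 8 (1R,2S)-1-phenyl-1-[(triisopropylsilyl)oxy]pent-4-en-2-yl but-3-enoate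
Product: 9 (4Z,7S)-7-{(R)-phenyl[(triisopropylsilyl)oxy]methyl}-6,7-dihydrooxepin-2(3H)-one
Conditions: Grubbs second-generation catalyst (7 mol %), 1,4-benzoquinone (15 mol %), CH2Cl2 (2 mM), reflux, Ar sparge
Reagents that add atoms: none
Why: Ring-closing olefin metathesis: the ruthenium alkylidene takes up one terminal vinyl group by [2+2] and retro-[2+2], the new alkylidene captures the second vinyl group within the same molecule, and ethene swept out by argon makes closure effectively irreversible. The closest known reaction type is RCM of alkenyl alkenoates to unsaturated ε-lactones, which is established for esters of secondary homoallylic alcohols. The one ring closed is the seven-membered oxepinone, formed by joining the two internal vinyl carbons as C3=C4 with loss of both terminal CH2 groups, and a ring of this size can hold only a Z alkene, the geometry that later gives the threo C3/C4 dioxygen pattern. No stereocentre is created, and C6 and C7 are spectators. The step needs cyclisation to outrun oligomerisation and needs the but-3-enoate alkene to stay out of conjugation: the branched C6 carbinol centre with its bulky CH(OTIPS)Ph arm raises the share of the folded ester rotamer, high dilution suppresses intermolecular metathesis, and benzoquinone intercepts the ruthenium hydrides that shift alkenes.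

Step 6
Reactants: 9 (4Z,7S)-7-{(R)-phenyl[(triisopropylsilyl)oxy]methyl}-6,7-dihydrooxepin-2(3H)-one
Product: 10 methyl (3Z,6S,7R)-6-hydroxy-7-phenyl-7-[(triisopropylsilyl)oxy]hept-3-enoate
Conditions: CSA (10 mol %), MeOH, rt; Et3N quench
Reagents that add atoms: methanol, CO
Why: Acid-catalysed transesterification (lactone methanolysis), in which excess methanol opens the strained ring ester; acid rather than alkoxide avoids alkene conjugation and silyl migration, and O6–H is freed as a directing group because the rather flat, flexible oxepinone with its pseudo-equatorial side chain offers no dependable facial bias of its own.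

Step 7
Reactants: 10 methyl (3Z,6S,7R)-6-hydroxy-7-phenyl-7-[(triisopropylsilyl)oxy]hept-3-enoate
Product: 11 methyl (3S,4R,6S,7R)-3,4-epoxy-6-hydroxy-7-phenyl-7-[(triisopropylsilyl)oxy]heptanoate (cis-epoxide)
Conditions: VO(acac)2 (5 mol %), t-BuOOH (decane), CH2Cl2, 0 °C → rt
Reagents that add atoms: tert-butyl hydroperoxide, CC(C)(C)OO
Why: Vanadium-catalysed hydroxyl-directed epoxidation of a homoallylic alcohol, in which oxygen is delivered inside a chair-like vanadate with the C7 branch equatorial and the C4–C5 rotamer fixed by allylic 1,3-strain of the Z alkene, which places the epoxide oxygen 4,6-syn to O6 (C4 R) and by suprafacial addition makes C3 S.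

Step 8
Reactants: 11 methyl (3S,4R,6S,7R)-3,4-epoxy-6-hydroxy-7-phenyl-7-[(triisopropylsilyl)oxy]heptanoate
Product: 14 (3aR,5S,6aR)-5-{(R)-phenyl[(triisopropylsilyl)oxy]methyl}hexahydrofuro[3,2-b]furan-2-one, via dihydroxy enoate 12 (not isolated), via oxolane hydroxy ester 13 (not isolated)
Conditions: NaOMe (0.3 equiv), MeOH, 0 °C → rt; AcOH quench
Reagents that add atoms: none
Why: Base-induced isomerisation of a β,γ-epoxy ester to a γ-hydroxy enoate (E1cB), then 5-exo-trig oxa-Michael addition and lactonisation, in which the C4–O bond is never broken so C4 stays R, O6 adds reversibly to C3, and only the adduct with CH2CO2Me cis to the C4 hydroxyl (C3 R) can lactonise, making the cis-fused bicycle with the C6 arm on its convex face the sink.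

Step 9
Reactants: 14 (3aR,5S,6aR)-5-{(R)-phenyl[(triisopropylsilyl)oxy]methyl}hexahydrofuro[3,2-b]furan-2-one
Product: 15 (3aR,5S,6aR)-5-[(R)-hydroxy(phenyl)methyl]hexahydrofuro[3,2-b]furan-2-one
Conditions: 48% aq HF, MeCN, 0 °C → rt
Reagents that add atoms: none
Why: Fluoride-driven silyl ether cleavage in acidic medium, which breaks only the O–Si bond so that C7 stays R, and which avoids the basic conditions under which retro-oxa-Michael opening would let the free O7–H re-add to give a pyran isomer.

Step 10
Reactants: 15 (3aR,5S,6aR)-5-[(R)-hydroxy(phenyl)methyl]hexahydrofuro[3,2-b]furan-2-one; 16 (S)-pinocembrin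
Product: 17 (2S)-5-hydroxy-7-{(S)-[(2S,3aR,6aR)-5-oxohexahydrofuro[3,2-b]furan-2-yl](phenyl)methoxy}-2-phenylchroman-4-one (target)
Conditions: PPh3, DIAD, THF, 0 °C → rt
Reagents that add atoms: none
Why: Mitsunobu etherification, in which the phenoxide displaces the C7 oxyphosphonium ion in an SN2 process that inverts C7 from R to S while the adjacent C6–O6 bond disfavours benzylic ionisation; only the acidic, unchelated 7-OH of 16 reacts because 5-OH is hydrogen-bonded to C4=O, and the neutral medium avoids chalcone ring opening, so flavanone C2 (S) and the lactone survive.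

Compound list
1 | methyl (R)-mandelate | O[C@@H](C(=O)OC)c1ccccc1 | starting material
2 | methyl (2R)-2-phenyl-2-[(triisopropylsilyl)oxy]acetate | CC(C)[Si](C(C)C)(C(C)C)O[C@@H](C(=O)OC)c1ccccc1 | intermediate
3 | (2R)-2-phenyl-2-[(triisopropylsilyl)oxy]acetaldehyde | CC(C)[Si](C(C)C)(C(C)C)O[C@@H](C=O)c1ccccc1 | intermediate
4 | (−)-B-allyldiisopinocampheylborane, from (+)-α-pinene | C=CCB([C@@H]1C[C@@H]2C[C@H]([C@H]1C)C2(C)C)[C@@H]1C[C@@H]2C[C@H]([C@H]1C)C2(C)C | starting material
5 | (1R,2S)-1-phenyl-1-[(triisopropylsilyl)oxy]pent-4-en-2-yl diisopinocampheylborinate | O([C@@H](CC=C)[C@H](O[Si](C(C)C)(C(C)C)C(C)C)c1ccccc1)B([C@@H]1C[C@@H]2C[C@H]([C@H]1C)C2(C)C)[C@@H]1C[C@@H]2C[C@H]([C@H]1C)C2(C)C | intermediate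
6 | (1R,2S)-1-phenyl-1-[(triisopropylsilyl)oxy]pent-4-en-2-ol | O[C@@H](CC=C)[C@H](O[Si](C(C)C)(C(C)C)C(C)C)c1ccccc1 | intermediate
7 | but-3-enoic acid | C=CCC(=O)O | starting material
8 | (1R,2S)-1-phenyl-1-[(triisopropylsilyl)oxy]pent-4-en-2-yl but-3-enoate | C=CCC(=O)O[C@@H](CC=C)[C@H](O[Si](C(C)C)(C(C)C)C(C)C)c1ccccc1 | intermediate
9 | (4Z,7S)-7-{(R)-phenyl[(triisopropylsilyl)oxy]methyl}-6,7-dihydrooxepin-2(3H)-one | O=C1C/C=C\C[C@@H]([C@H](O[Si](C(C)C)(C(C)C)C(C)C)c2ccccc2)O1 | intermediate
10 | methyl (3Z,6S,7R)-6-hydroxy-7-phenyl-7-[(triisopropylsilyl)oxy]hept-3-enoate | COC(=O)C/C=C\C[C@H](O)[C@H](O[Si](C(C)C)(C(C)C)C(C)C)c1ccccc1 | intermediate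
11 | methyl (3S,4R,6S,7R)-3,4-epoxy-6-hydroxy-7-phenyl-7-[(triisopropylsilyl)oxy]heptanoate | COC(=O)C[C@@H]1O[C@@H]1C[C@H](O)[C@H](O[Si](C(C)C)(C(C)C)C(C)C)c1ccccc1 | intermediate
12 | methyl (2E,4R,6S,7R)-4,6-dihydroxy-7-phenyl-7-[(triisopropylsilyl)oxy]hept-2-enoate | COC(=O)/C=C/[C@H](O)C[C@H](O)[C@H](O[Si](C(C)C)(C(C)C)C(C)C)c1ccccc1 | intermediate
13 | methyl 2-[(2R,3R,5S)-3-hydroxy-5-{(R)-phenyl[(triisopropylsilyl)oxy]methyl}oxolan-2-yl]acetate | COC(=O)C[C@H]1O[C@H]([C@H](O[Si](C(C)C)(C(C)C)C(C)C)c2ccccc2)C[C@H]1O | intermediate
14 | (3aR,5S,6aR)-5-{(R)-phenyl[(triisopropylsilyl)oxy]methyl}hexahydrofuro[3,2-b]furan-2-one | O=C1C[C@H]2O[C@H]([C@H](O[Si](C(C)C)(C(C)C)C(C)C)c3ccccc3)C[C@H]2O1 | intermediate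
15 | (3aR,5S,6aR)-5-[(R)-hydroxy(phenyl)methyl]hexahydrofuro[3,2-b]furan-2-one | O=C1C[C@H]2O[C@H]([C@H](O)c3ccccc3)C[C@H]2O1 | intermediate
16 | (S)-pinocembrin, (2S)-5,7-dihydroxy-2-phenylchroman-4-one | Oc1cc(O)c2c(c1)O[C@H](c1ccccc1)CC2=O | starting material
17 | (2S)-5-hydroxy-7-{(S)-[(2S,3aR,6aR)-5-oxohexahydrofuro[3,2-b]furan-2-yl](phenyl)methoxy}-2-phenylchroman-4-one | O=C1C[C@H]2O[C@H]([C@@H](Oc3cc(O)c4c(c3)O[C@H](c3ccccc3)CC4=O)c3ccccc3)C[C@H]2O1 | target

Total step count: 10
Longest linear sequence: 10 steps (1 → 17)

Steps most likely to fail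

Step 5. Ring closure may lose to oligomerisation by acyclic diene metathesis, because the ester rests in its extended rotamer. It may also lose to hydride-induced alkene migration followed by closure of a smaller ring. The fallback sets out from 6 and comes back at 10, and it replaces ring-enforced geometry by catalyst-enforced geometry. The free homoallylic alcohol 6 undergoes Z-selective cross-metathesis with excess methyl but-3-enoate under a cyclometalated ruthenium nitrato catalyst (THF, 35 °C, ethene vented). This should give hydroxy ester 10 directly and skip 8 and 9. The detour makes no compound outside the list (F0).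

Step 10. The oxyphosphonium ion of the hindered benzylic carbinol may ionise, which would erode inversion. It may also eliminate, or be captured by the hydrazide instead of the phenoxide. The fallback sets out from 15 and comes back at 17, and it changes the activation mode to an oxidation–reduction condensation. Alcohol 15 is converted with Ph2PCl, Et3N and catalytic DMAP in THF into the diphenylphosphinite of 15 F1. With 16 and 2,6-dimethyl-1,4-benzoquinone in CH2Cl2 at rt, F1 should pass its carbinol carbon to the 7-phenoxide with inversion under neutral conditions suited to hindered secondary alcohols.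

Step 7. Facial selectivity may be poor if oxygen transfer runs through a competing boat-like vanadate or through undirected background oxidation. The fallback sets out from 10 and comes back at 14, and it delivers the C4 oxygen from a tether on O6. Boc2O and DMAP in MeCN give the tert-butyl carbonate of 10 F2. IBr in toluene at −80 °C closes F2 through a chair with equatorial substituents to the 4,6-syn cyclic iodocarbonate F3. K2CO3 in MeOH then cleaves the carbonate, removes the C3 iodide by epoxide closure or elimination, and carries the material through the same oxa-Michael and lactonisation sequence to 14.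

Further compounds
F0 | step 5 | none | none
F1 | step 10 | (R)-[(2S,3aR,6aR)-5-oxohexahydrofuro[3,2-b]furan-2-yl](phenyl)methyl diphenylphosphinite | O=C1C[C@H]2O[C@H]([C@H](OP(c3ccccc3)c3ccccc3)c3ccccc3)C[C@H]2O1
F2 | step 7 | methyl (3Z,6S,7R)-6-[(tert-butoxycarbonyl)oxy]-7-phenyl-7-[(triisopropylsilyl)oxy]hept-3-enoate | COC(=O)C/C=C\C[C@H](OC(=O)OC(C)(C)C)[C@H](O[Si](C(C)C)(C(C)C)C(C)C)c1ccccc1
F3 | step 7 | methyl (3R)-3-iodo-3-[(4R,6S)-2-oxo-6-{(R)-phenyl[(triisopropylsilyl)oxy]methyl}-1,3-dioxan-4-yl]propanoate | COC(=O)C[C@@H](I)[C@H]1C[C@@H]([C@H](O[Si](C(C)C)(C(C)C)C(C)C)c2ccccc2)OC(=O)O1
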